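Locants: ring C1 (stereocentre) to C14 with C3=C4(Me), C7=C8(C15H2OH), C11=C12(Me); side chain on C1 is C16(=CH2)–C17H2–C18H2–C19H=C20Me2.
Enabling feature: the ring bond C9–C10 is the central bond of the 1,5-diene C7=C8–C9–C10–C11=C12, and C8 carries C15. C7=C8(C15)–C9 is thus the product pattern of an SN2′ attack on a Baylis–Hillman acetate, and C10 is the α-carbon of an E-allyl sulfone.
Retrosynthesis: put SO2Ph on C10 and take C15 to the ester; cut the 14-membered ring at C9–C10; then cut the chain at C7–C8 (Baylis–Hillman), C10–S, C11=C12 (Horner–Wadsworth–Emmons), C4–C5 (B-alkyl Suzuki), C3=C4 (iodo-Wittig), the C3/C12 carbonyls (glycol cleavage of the limonene ring) and C17–C18 (prenylation).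
Forward: prenylate limonene-1,2-diol at the isopropenyl methyl, cleave the six-membered ring, grow the aldehyde arm (C3 to C7), then the ketone arm (C12 to C10–SO2Ph), add the acrylate (C8, C9, C15), close the only ring of the target at C9–C10, reduce the ester, remove the sulfone.
Stereochemistry: C1 (R) is C4 of the (R)-limonene-derived diol and is never touched; C3=C4 (Z) comes from a Z-selective α-iodo Wittig reaction and a stereoretentive coupling; C11=C12 (E) from the Horner–Wadsworth–Emmons step; C7=C8 (E, ring carbons C6 and C9 cis) from the elimination half of the ring closure.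

Key step: step 11

Remark: the C7 carbinol centre (16 to 19) and the sulfonyl-bearing C10 centre (19 to 21) are formed without control and their SMILES leave them open; both centres disappear (steps 11 and 13), so this has no consequence.

Step 1
Reactants: 1 (1S,2S,4R)-limonene-1,2-diol [(1S,2S,4R)-1-methyl-4-(prop-1-en-2-yl)cyclohexane-1,2-diol]; 2 prenyl bromide (1-bromo-3-methylbut-2-ene)
Product: 4 (1S,2S,4R)-1-methyl-4-(6-methylhepta-1,5-dien-2-yl)cyclohexane-1,2-diol, via trilithiated diol 3 (not isolated)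
Conditions: n-BuLi (3.3 equiv), TMEDA, hexane/Et2O, 0 °C → rt; then 2, THF, −78 °C → 0 °C; then H2O
Reagents that add atoms: none
Why: with both hydroxyls capped as lithium alkoxides, n-BuLi/TMEDA metalates the only allylic methyl (the isopropenyl CH3, as in the allylic lithiation of limonene and of the alkoxide of 3-methylbut-3-en-1-ol) to a symmetric 2-substituted allyllithium that prenyl bromide C-alkylates (SN2), completing the side chain; the ring stereocentre (C4 of the diol, C1 of the target) is not deprotonated and stays R.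

Step 2
Reactants: 4 (1S,2S,4R)-1-methyl-4-(6-methylhepta-1,5-dien-2-yl)cyclohexane-1,2-diol
Product: 5 (3R)-3-(6-methylhepta-1,5-dien-2-yl)-6-oxoheptanal
Conditions: NaIO4, THF/H2O, 0 °C → rt
Reagents that add atoms: none
Why: Malaprade glycol cleavage (cyclic periodate ester of the diequatorial chair) opens the six-membered ring to the C3 aldehyde and the C12 methyl ketone; the stereocentre is β to the aldehyde and cannot epimerise.

Step 3
Reactants: 5 (3R)-3-(6-methylhepta-1,5-dien-2-yl)-6-oxoheptanal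
Product: 6 (5R,7Z)-8-iodo-5-(6-methylhepta-1,5-dien-2-yl)non-7-en-2-one
Conditions: EtPPh3I, n-BuLi, THF, rt; I2, −78 °C; NaN(SiMe3)2, −20 °C; then 5, −78 °C → −20 °C
Reagents that add atoms: ethyltriphenylphosphonium iodide (CC[P+](c1ccccc1)(c1ccccc1)c1ccccc1.[I-]); iodine (II)
Why: Wittig olefination with (1-iodoethylidene)triphenylphosphorane (Stork–Zhao type) should take the aldehyde in preference to the less electrophilic methyl ketone at low temperature and give the (Z)-2-iodoalkene under kinetic control, which fixes the later Z geometry of C3=C4.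

Step 4
Reactants: 6 (5R,7Z)-8-iodo-5-(6-methylhepta-1,5-dien-2-yl)non-7-en-2-one; 7 acrolein diethyl acetal (3,3-diethoxyprop-1-ene)
Product: 9 (5R,7Z)-11,11-diethoxy-8-methyl-5-(6-methylhepta-1,5-dien-2-yl)undec-7-en-2-one, via B-alkyl-9-BBN 8 (not isolated)
Conditions: 7 (slight excess), 9-BBN-H, THF, 0 °C → rt; then 6, Pd(dppf)Cl2 (5 mol %), AsPh3, Cs2CO3, DMF/H2O, rt
Reagents that add atoms: none
Why: B-alkyl Suzuki–Miyaura coupling of the anti-Markovnikov 9-BBN adduct of 7 proceeds with retention at the alkenyl carbon, so C5 takes the place of iodine cis to C2 and the Z-trisubstituted C3=C4 alkene results; the ketone is safe because no B–H is left.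

Step 5
Reactants: 9 (5R,7Z)-11,11-diethoxy-8-methyl-5-(6-methylhepta-1,5-dien-2-yl)undec-7-en-2-one
Product: 10 ethyl (2E,6R,8Z)-12,12-diethoxy-3,9-dimethyl-6-(6-methylhepta-1,5-dien-2-yl)dodeca-2,8-dienoate
Conditions: (i-PrO)2P(O)CH2CO2Et, NaH, THF, 0 °C → 50 °C
Reagents that add atoms: ethyl 2-(diisopropoxyphosphoryl)acetate (CCOC(=O)CP(=O)(OC(C)C)OC(C)C)
Why: Horner–Wadsworth–Emmons olefination of the methyl ketone adds C11 and C10 and should favour the E enoate (ester trans to the longer C13 chain, reinforced by the bulky phosphonate esters); any Z isomer is to be removed by chromatography here or at 11.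

Step 6
Reactants: 10 ethyl (2E,6R,8Z)-12,12-diethoxy-3,9-dimethyl-6-(6-methylhepta-1,5-dien-2-yl)dodeca-2,8-dienoate
Product: 11 (2E,6R,8Z)-12,12-diethoxy-3,9-dimethyl-6-(6-methylhepta-1,5-dien-2-yl)dodeca-2,8-dien-1-ol
Conditions: i-Bu2AlH, CH2Cl2, −78 °C; aq. KNaC4H4O6
Reagents that add atoms: none
Why: 1,2-reduction of the α,β-unsaturated ester by i-Bu2AlH gives the E allylic alcohol without touching the acetal or the alkenes.

Step 7
Reactants: 11 (2E,6R,8Z)-12,12-diethoxy-3,9-dimethyl-6-(6-methylhepta-1,5-dien-2-yl)dodeca-2,8-dien-1-ol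
Product: 13 {[(2E,6R,8Z)-12,12-diethoxy-3,9-dimethyl-6-(6-methylhepta-1,5-dien-2-yl)dodeca-2,8-dien-1-yl]sulfonyl}benzene, via allylic mesylate 12 (not isolated)
Conditions: MsCl, Et3N, THF, −40 °C; then PhSO2Na, Bu4NI (cat.), DMF, 0 °C → rt
Reagents that add atoms: sodium benzenesulfinate ([Na+].[O-]S(=O)c1ccccc1)
Why: the primary allylic mesylate is displaced by the sulfur atom of the sulfinate in an SN2 reaction at C10 (no transposition to the hindered tertiary C12), giving the E-allyl phenyl sulfone that will acidify C10.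

Step 8
Reactants: 13 {[(2E,6R,8Z)-12,12-diethoxy-3,9-dimethyl-6-(6-methylhepta-1,5-dien-2-yl)dodeca-2,8-dien-1-yl]sulfonyl}benzene
Product: 14 (4Z,7R,10E)-4,10-dimethyl-7-(6-methylhepta-1,5-dien-2-yl)-12-(phenylsulfonyl)dodeca-4,10-dienal
Conditions: PPTS, acetone/H2O, 50 °C
Reagents that add atoms: water (O)
Why: mild acid-catalysed acetal hydrolysis frees the C7 aldehyde under conditions that leave the alkenes and the sulfone alone.

Step 9
Reactants: 14 (4Z,7R,10E)-4,10-dimethyl-7-(6-methylhepta-1,5-dien-2-yl)-12-(phenylsulfonyl)dodeca-4,10-dienal; 15 methyl acrylate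
Product: 16 methyl (6Z,9R,12E)-3-hydroxy-6,12-dimethyl-2-methylidene-9-(6-methylhepta-1,5-dien-2-yl)-14-(phenylsulfonyl)tetradeca-6,12-dienoate (both epimers at the carbinol carbon, ring locant C7)
Conditions: 15 (excess), DABCO, MeOH, rt
Reagents that add atoms: none
Why: the Morita–Baylis–Hillman reaction of the unhindered aliphatic aldehyde attaches the acrylate through its α-carbon (C8), bringing in C8, C9 and C15 in the right pattern; the new C7 centre forms without control, which is irrelevant because C7 becomes sp2 in step 11.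

Step 10
Reactants: 16 methyl (6Z,9R,12E)-3-hydroxy-6,12-dimethyl-2-methylidene-9-(6-methylhepta-1,5-dien-2-yl)-14-(phenylsulfonyl)tetradeca-6,12-dienoate
Product: 17 methyl (6Z,9R,12E)-3-acetoxy-6,12-dimethyl-2-methylidene-9-(6-methylhepta-1,5-dien-2-yl)-14-(phenylsulfonyl)tetradeca-6,12-dienoate
Conditions: Ac2O, pyridine, DMAP (cat.), CH2Cl2, 0 °C
Reagents that add atoms: acetic anhydride (CC(=O)OC(C)=O)
Why: O-acetylation of the secondary allylic alcohol turns the C7 oxygen into the leaving group of the SN2′ step.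

Step 11
Reactants: 17 methyl (6Z,9R,12E)-3-acetoxy-6,12-dimethyl-2-methylidene-9-(6-methylhepta-1,5-dien-2-yl)-14-(phenylsulfonyl)tetradeca-6,12-dienoate
Product: 20 methyl (1E,5Z,8R,11E)-5,11-dimethyl-8-(6-methylhepta-1,5-dien-2-yl)-13-(phenylsulfonyl)cyclotetradeca-1,5,11-triene-1-carboxylate (both epimers at the sulfonyl carbon, ring locant C10), via lithiated sulfone 18 (not isolated), via macrocyclic ester enolate 19 (not isolated)
Conditions: LiN(SiMe3)2 (1.05 equiv), THF (0.002 M), −78 °C, then slowly to 0 °C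
Reagents that add atoms: none
Why: LiN(SiMe3)2 removes the most acidic proton (C10–H, α to the sulfone and allylic) at −78 °C, and on warming the sulfonyl-stabilised allyl anion 18 adds through C10 to C9, the unsubstituted terminus of the 2-(1-acetoxyalkyl)acrylate, to give ester enolate 19, which expels the C7 acetate (E1cB), a net SN2′ substitution. The closest known reaction types are the SN2′ alkylation of Baylis–Hillman acetates by stabilised carbanions and the sulfone-carbanion ring closures used for 14-membered cembranoid rings. The 14-membered ring closes in the 14-endo-trig mode (C9 is attacked, C8 lies inside the new ring). The new C10 centre forms as both epimers and is erased in step 13, while the new C7=C8 alkene should be E (C6 and C9 cis, ester trans to C6) because in the E1cB transition state the C6 chain turns away from the enolate carbon (allylic strain), the same sense that makes this tiglate-type geometry the thermodynamic one. The step needs ring closure over oligomerisation (the anion is formed cold at 0.002 M before addition can start), α- over γ-attack of the allyl anion (the sulfone localises reactivity at C10, and γ-attack at C12 would have to build a quaternary centre) and attack at C9 over C7 (C9 is the free CH2 Michael terminus and the leaving group sits on C7).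

Step 12
Reactants: 20 methyl (1E,5Z,8R,11E)-5,11-dimethyl-8-(6-methylhepta-1,5-dien-2-yl)-13-(phenylsulfonyl)cyclotetradeca-1,5,11-triene-1-carboxylate
Product: 21 [(1E,5Z,8R,11E)-5,11-dimethyl-8-(6-methylhepta-1,5-dien-2-yl)-13-(phenylsulfonyl)cyclotetradeca-1,5,11-trien-1-yl]methanol
Conditions: i-Bu2AlH, CH2Cl2, −78 °C; aq. KNaC4H4O6
Reagents that add atoms: none
Why: 1,2-reduction of the trisubstituted enoate by i-Bu2AlH gives the C15 hydroxymethyl group with the C7=C8 geometry unchanged; the sulfone is inert at −78 °C.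

Step 13
Reactants: 21 [(1E,5Z,8R,11E)-5,11-dimethyl-8-(6-methylhepta-1,5-dien-2-yl)-13-(phenylsulfonyl)cyclotetradeca-1,5,11-trien-1-yl]methanol
Product: 22 [(1E,5Z,8R,11E)-5,11-dimethyl-8-(6-methylhepta-1,5-dien-2-yl)cyclotetradeca-1,5,11-trien-1-yl]methanol (CNP0237384.1)
Conditions: PdCl2(dppp) (5 mol %), LiBHEt3, THF, 0 °C; then H2O
Reagents that add atoms: none
Why: palladium-catalysed hydride desulfonylation of the allylic sulfone (ionisation of C10–S by zerovalent palladium to the π-allyl complex, hydride delivery to the less substituted terminus C10) replaces SO2Ph by H with C11=C12 kept in place and E; the first equivalent of hydride only turns the free alcohol into its lithium alkoxide.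

Compound list
1 | (1S,2S,4R)-limonene-1,2-diol | C=C(C)[C@@H]1CC[C@](C)(O)[C@@H](O)C1 | starting material
2 | prenyl bromide (1-bromo-3-methylbut-2-ene) | CC(C)=CCBr | starting material
3 | trilithiated diol (dilithium dialkoxide allyllithium of 1) | [Li]CC(=C)[C@@H]1CC[C@](C)(O[Li])[C@@H](O[Li])C1 | intermediate
4 | (1S,2S,4R)-1-methyl-4-(6-methylhepta-1,5-dien-2-yl)cyclohexane-1,2-diol | C=C(CCC=C(C)C)[C@@H]1CC[C@](C)(O)[C@@H](O)C1 | intermediate
5 | (3R)-3-(6-methylhepta-1,5-dien-2-yl)-6-oxoheptanal | C=C(CCC=C(C)C)[C@H](CCC(C)=O)CC=O | intermediate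
6 | (5R,7Z)-8-iodo-5-(6-methylhepta-1,5-dien-2-yl)non-7-en-2-one | C=C(CCC=C(C)C)[C@H](CCC(C)=O)C/C=C(/C)I | intermediate
7 | acrolein diethyl acetal (3,3-diethoxyprop-1-ene) | C=CC(OCC)OCC | starting material
8 | 9-(3,3-diethoxypropyl)-9-borabicyclo[3.3.1]nonane | CCOC(CCB1C2CCCC1CCC2)OCC | intermediate
9 | (5R,7Z)-11,11-diethoxy-8-methyl-5-(6-methylhepta-1,5-dien-2-yl)undec-7-en-2-one | C=C(CCC=C(C)C)[C@H](CCC(C)=O)C/C=C(/C)CCC(OCC)OCC | intermediate
10 | ethyl (2E,6R,8Z)-12,12-diethoxy-3,9-dimethyl-6-(6-methylhepta-1,5-dien-2-yl)dodeca-2,8-dienoate | C=C(CCC=C(C)C)[C@H](CC/C(C)=C/C(=O)OCC)C/C=C(/C)CCC(OCC)OCC | intermediate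
11 | (2E,6R,8Z)-12,12-diethoxy-3,9-dimethyl-6-(6-methylhepta-1,5-dien-2-yl)dodeca-2,8-dien-1-ol | C=C(CCC=C(C)C)[C@H](CC/C(C)=C/CO)C/C=C(/C)CCC(OCC)OCC | intermediate
12 | (2E,6R,8Z)-12,12-diethoxy-3,9-dimethyl-6-(6-methylhepta-1,5-dien-2-yl)dodeca-2,8-dien-1-yl methanesulfonate | C=C(CCC=C(C)C)[C@H](CC/C(C)=C/COS(C)(=O)=O)C/C=C(/C)CCC(OCC)OCC | intermediate
13 | {[(2E,6R,8Z)-12,12-diethoxy-3,9-dimethyl-6-(6-methylhepta-1,5-dien-2-yl)dodeca-2,8-dien-1-yl]sulfonyl}benzene | C=C(CCC=C(C)C)[C@H](CC/C(C)=C/CS(=O)(=O)c1ccccc1)C/C=C(/C)CCC(OCC)OCC | intermediate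
14 | (4Z,7R,10E)-4,10-dimethyl-7-(6-methylhepta-1,5-dien-2-yl)-12-(phenylsulfonyl)dodeca-4,10-dienal | C=C(CCC=C(C)C)[C@H](CC/C(C)=C/CS(=O)(=O)c1ccccc1)C/C=C(/C)CCC=O | intermediate
15 | methyl acrylate | C=CC(=O)OC | starting material
16 | methyl (6Z,9R,12E)-3-hydroxy-6,12-dimethyl-2-methylidene-9-(6-methylhepta-1,5-dien-2-yl)-14-(phenylsulfonyl)tetradeca-6,12-dienoate, both C3 epimers | C=C(CCC=C(C)C)[C@H](CC/C(C)=C/CS(=O)(=O)c1ccccc1)C/C=C(/C)CCC(O)C(=C)C(=O)OC | intermediate
17 | methyl (6Z,9R,12E)-3-acetoxy-6,12-dimethyl-2-methylidene-9-(6-methylhepta-1,5-dien-2-yl)-14-(phenylsulfonyl)tetradeca-6,12-dienoate, both C3 epimers | C=C(CCC=C(C)C)[C@H](CC/C(C)=C/CS(=O)(=O)c1ccccc1)C/C=C(/C)CCC(OC(C)=O)C(=C)C(=O)OC | intermediate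
18 | lithiated sulfone (17 lithiated at the sulfonyl-bearing carbon, ring locant C10) | C=C(CCC=C(C)C)[C@H](CC/C(C)=C/C([Li])S(=O)(=O)c1ccccc1)C/C=C(/C)CCC(OC(C)=O)C(=C)C(=O)OC | intermediate
19 | macrocyclic lithium ester enolate (ring closed at C9–C10, C7 acetate still in place) | C=C(CCC=C(C)C)[C@H]1C/C=C(/C)CCC(OC(C)=O)C(=C(O[Li])OC)CC(S(=O)(=O)c2ccccc2)/C=C(\C)CC1 | intermediate
20 | methyl (1E,5Z,8R,11E)-5,11-dimethyl-8-(6-methylhepta-1,5-dien-2-yl)-13-(phenylsulfonyl)cyclotetradeca-1,5,11-triene-1-carboxylate, both C13 epimers | C=C(CCC=C(C)C)[C@H]1C/C=C(/C)CC/C=C(/C(=O)OC)CC(S(=O)(=O)c2ccccc2)/C=C(\C)CC1 | intermediate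
21 | [(1E,5Z,8R,11E)-5,11-dimethyl-8-(6-methylhepta-1,5-dien-2-yl)-13-(phenylsulfonyl)cyclotetradeca-1,5,11-trien-1-yl]methanol, both C13 epimers | C=C(CCC=C(C)C)[C@H]1C/C=C(/C)CC/C=C(/CO)CC(S(=O)(=O)c2ccccc2)/C=C(\C)CC1 | intermediate
22 | [(1E,5Z,8R,11E)-5,11-dimethyl-8-(6-methylhepta-1,5-dien-2-yl)cyclotetradeca-1,5,11-trien-1-yl]methanol | C=C(CCC=C(C)C)[C@H]1C/C=C(/C)CC/C=C(/CO)CC/C=C(\C)CC1 | target

Total step count: 13. Longest linear sequence: 13 (the route is fully linear from 1).

Steps most likely to fail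

Step 11. Oligomerisation may outrun ring closure, the carbanion may be acylated by the acetate or the ester, or geometric control may be lost in the elimination that sets C7=C8. The fallback sets out from 16: allylic bromination with transposition (NBS, Me2S, CH2Cl2, 0 °C → rt) should give methyl (2Z,6Z,9R,12E)-2-(bromomethyl)-6,12-dimethyl-9-(6-methylhepta-1,5-dien-2-yl)-14-(phenylsulfonyl)tetradeca-2,6,12-trienoate F1, in which the C7=C8 geometry is already fixed as the thermodynamic one. Deprotonation of the sulfone (LiN(SiMe3)2, THF, high dilution, −78 °C → 0 °C) and direct SN2 displacement of the primary allylic bromide at C9, the classical sulfone-alkylation ring closure, then forms the same C9–C10 bond. The route is rejoined at 20.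

Step 3. The ylide may also attack the methyl ketone, the iodo-ylide may decompose before it reacts (giving non-iodinated alkene), or Z selectivity may erode. The fallback sets out from 5: Ramirez dibromo-olefination of the aldehyde (CBr4, PPh3, CH2Cl2, 0 °C) gives (5R)-8,8-dibromo-5-(6-methylhepta-1,5-dien-2-yl)oct-7-en-2-one F2. Trans-selective Negishi monomethylation (MeZnCl, Pd(DPEphos)Cl2, THF, rt; the bromine trans to the chain reacts first and the ketone tolerates the organozinc) gives (5R,7Z)-8-bromo-5-(6-methylhepta-1,5-dien-2-yl)non-7-en-2-one F3. F3 takes the place of 6 in the B-alkyl Suzuki coupling with 8 under the conditions of step 4, and the route is rejoined at 9.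

Step 1. Allylic metalation may stay incomplete because the dilithium dialkoxide aggregates or precipitates, and O-alkylation may compete. The fallback sets out from 1: the diol is masked as its acetonide (3aS,5R,7aS)-2,2,7a-trimethyl-5-(prop-1-en-2-yl)hexahydro-1,3-benzodioxole F4 (2,2-dimethoxypropane, PPTS, CH2Cl2). F4 is metalated at the isopropenyl methyl with n-BuLi/KOt-Bu (THF, −78 °C → −50 °C) and alkylated with 2 to give (3aS,5R,7aS)-2,2,7a-trimethyl-5-(6-methylhepta-1,5-dien-2-yl)hexahydro-1,3-benzodioxole F5. H5IO6 in THF/H2O then hydrolyses the acetal and cleaves the diol in one flask, and the route is rejoined at 5.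

Further compounds
F1 | step 11 | methyl (2Z,6Z,9R,12E)-2-(bromomethyl)-6,12-dimethyl-9-(6-methylhepta-1,5-dien-2-yl)-14-(phenylsulfonyl)tetradeca-2,6,12-trienoate | C=C(CCC=C(C)C)[C@H](CC/C(C)=C/CS(=O)(=O)c1ccccc1)C/C=C(/C)CC/C=C(/C(=O)OC)CBr
F2 | step 3 | (5R)-8,8-dibromo-5-(6-methylhepta-1,5-dien-2-yl)oct-7-en-2-one | C=C(CCC=C(C)C)[C@H](CCC(C)=O)CC=C(Br)Br
F3 | step 3 | (5R,7Z)-8-bromo-5-(6-methylhepta-1,5-dien-2-yl)non-7-en-2-one | C=C(CCC=C(C)C)[C@H](CCC(C)=O)C/C=C(/C)Br
F4 | step 1 | (3aS,5R,7aS)-2,2,7a-trimethyl-5-(prop-1-en-2-yl)hexahydro-1,3-benzodioxole | C=C(C)[C@@H]1CC[C@]2(C)OC(C)(C)O[C@H]2C1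
F5 | step 1 | (3aS,5R,7aS)-2,2,7a-trimethyl-5-(6-methylhepta-1,5-dien-2-yl)hexahydro-1,3-benzodioxole | C=C(CCC=C(C)C)[C@@H]1CC[C@]2(C)OC(C)(C)O[C@H]2C1
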